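(The constants used here belong to no real substance; the rest is arithmetic.)

Tuesday's flask and Monday's are neighbours, alike in their charges and apart in the feed of electrophile, 2.0 s against 20 s, and Friday's, Wednesday's and Sunday's stand beside them.

    acidic substrate + free base ⇌ protonated base + anion, settled at all times (K1 = 0.33, ΔH1 = 5.00 kJ mol⁻¹)
    electrophile + anion → target (k2 = 2.31 M⁻¹ s⁻¹, Ea2 = 46.0 kJ mol⁻¹)
    solid base ⇌ free base, rate k3*(cs3 - [free base]) while solid is left; crystals form when [free base] > cs3 (cs3 = 33 mM, k3 = 0.454 s⁻¹)
    electrophile + protic impurity → quenched reagent (k4 = 0.103 M⁻¹ s⁻¹, Ea4 = 46.0 kJ mol⁻¹)
    (constants at 20 °C)

in all of them: solid base 1.00 equiv; protic impurity 0.150 M; time 30 s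
- Monday's: acidic substrate 0.30 M; electrophile 1.05 equiv (fed, over 20 s); temperature 20 °C; all else is in the flask from the start; the feed brings no volume worth counting
- Sunday's: acidic substrate 0.30 M (fed, over 20 s); electrophile 1.05 equiv; the addition at 0 °C, then warmed to 20 °C; the feed brings no volume worth counting
- Friday's: acidic substrate 0.30 M (fed, over 20 s); electrophile 1.05 equiv; temperature 20 °C; all else is in the flask from the start; the feed brings no volume worth counting
- Wednesday's: acidic substrate 0.30 M; electrophile 1.05 equiv; everything together at the start at 0 °C, warmed to 20 °C at 20 s
- Tuesday's: acidic substrate 0.30 M; electrophile 1.05 equiv (fed, over 2.0 s); temperature 20 °C; all else is in the flask from the start; the feed brings no volume worth counting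

- solid base is a solid; its amount is given per volume of the solution
- all constants are for 20 °C and move with temperature by the activation energies and enthalpies
- at the start none of the solid base is in solution

- the flask with the highest amount of target, in percent of the acidic substrate charged ("all alike" if they lie within 1.5 percentage points) (Monday's / Sunday's / Friday's / Wednesday's / Tuesday's / all alike)
- final target, as a percentage of the acidic substrate charged, in Monday's
- final target, as a percentage of the acidic substrate charged, in Sunday's
- final target, as a percentage of the acidic substrate charged, in Friday's
- final target, as a percentage of the acidic substrate charged, in Wednesday's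
- final target, as a percentage of the acidic substrate charged, in Tuesday's

**What do you count to rank these flasks?**
Lifetimes of the electrophile. It reacts along two paths, with the anion to give target and with the protic impurity to give quenched reagent. Each path is pseudo-first-order in electrophile, provided its partner stays roughly steady.

**How much anion do you take?**
The balance gives c anion = K1 × c free base × c acidic substrate / c protonated base. I take c free base near its solubility, 33 mM, and I assume that in the middle of the run the last two concentrations are about equal. So c anion is about 0.0109 M.

**And the two rate constants?**
The path to target runs at 0.0252 s⁻¹ and the path to quenched reagent at 0.0154 s⁻¹. The inverse of their sum, 24.6 s, is what I call the working lifetime of the electrophile.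

**When does your clock start? The feeds differ.**
I start it at the middle of the feed, since that is the mean moment of arrival. In Tuesday's flask that leaves 1.18 lifetimes. Monday's flask feeds electrophile over 20 s, so it gets 0.812 lifetimes, of which 0.503 fall on the path to target. Friday's flask feeds acidic substrate instead, so its electrophile stands there from the start. Its path to quenched reagent therefore runs for the full 30 s, which counts 0.462, while I start its path to target at the middle of the feed, which again counts 0.503. Friday's flask thus gets 0.967 lifetimes, more than Monday's, and the excess lies on the path to quenched reagent.

**The cold flasks?**
The activation energies, 46.0 kJ mol⁻¹ and 46.0 kJ mol⁻¹, are equal, so cooling to 0 °C scales both paths alike, to 0.251 of their rate. I let each cold second count for that fraction of a second and neglect the small shift in K1. Wednesday's flask then gets 0.610 lifetimes, of which 0.378 fall on the path to target. Sunday's flask, which like Friday's feeds acidic substrate, counts 0.231 on the path to quenched reagent from the start and 0.315 on the path to target from the middle of its cold feed. Target is what is asked, so I rank by the count on the path to target, which in Tuesday's flask is 0.730. My order is therefore Tuesday's first, then Monday's, then Friday's, which has the same count on that path but more on the path to quenched reagent, then Wednesday's, then Sunday's.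

**A count is not a yield. What does Tuesday's flask give?**
After 1.18 lifetimes, 30.8 % of the electrophile remains. Of what reacts, 62.0 % goes to target. That makes target 42.9 % of the electrophile charged, and the electrophile charge is 1.05 equiv.

The forecast gives Tuesday's as highest, with 50 % there, 46.5 % in Monday's, 45 % in Friday's, 41.5 % in Wednesday's and 40 % in Sunday's, on the ground that “Having electrophile present early makes the best use of the limited time”.

The simulation puts Tuesday's highest at 49.7 %, followed by Monday's at 45.9 %, Friday's at 44.3 %, Wednesday's at 41.5 % and Sunday's at 38.7 %. In Tuesday's flask, 32.8 % of the electrophile charged stands at 30.0 s, where the count of 24.6 s lifetimes gave 30.8 %. The same lifetime, applied to Monday's flask over its 0.812 lifetimes, gives 44.4 % of the electrophile remaining, and Monday's flask holds 41.4 % of its charge at 30.0 s.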